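## Retrosynthetic overview

1. Target 17 ⇐ allyl ester 16 (neutral deallylation) ⇐ Horner–Wadsworth–Emmons olefination of methyl ketone 14 with phosphonate 15 (C13=C14, E).
2. 14 ⇐ tricyclic enol ether 13/12/11 (an 18-functionalised sclareol oxide); its pyran ring masks both the 8α-OH and the C13 ketone, and the C18–O bond comes from a C18–Si bond (Tamao–Fleming).
3. 11 ⇐ acyclic (E,E,E)-silyl trienone 10 by one new enantioselective, β-silicon-steered bicyclisation: ring A, then ring B, then the pyran; it sets C4, C5, C10, C9 and C8.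
4. 10 ⇐ (E,E)-farnesyl bromide 1 + ethyl acetoacetate 2; the terminal (E)-methyl is converted into CH2OH (SeO2), CH2Cl, then CH2SiMe2Ph.

Assumption: the cyclised compounds are named with labdane numbering in the normal series (5α-H, 9α-H, 10β-CH3; C18 = 4α carbon, C19 = 4β methyl), so the target is (4R,5R,8R,9R,10S,13E)-18-acetoxy-8α-hydroxylabd-13-en-15-oic acid.
Assumption: the (S,S) antipode of the step 7 catalyst is taken to give the normal series; if the sense of induction is opposite, the (R,R) antipode is used.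

## Route

Step 1
Reactants: 1 (2E,6E)-farnesyl bromide; 2 ethyl acetoacetate
Product: 5 (5E,9E)-6,10,14-trimethylpentadeca-5,9,13-trien-2-one, via keto ester 3 (not isolated), via keto acid 4 (not isolated)
Conditions: NaOEt, EtOH, 0 °C → rt; then 2 M aq. NaOH, 50 °C; then HCl to pH 4, 50 °C
Reagents that add atoms: none
Why: Acetoacetic ester synthesis: the sodium enolate of 2 is C-alkylated by the primary allylic bromide in an SN2 reaction (no allylic shift, E-alkenes untouched), and saponification followed by decarboxylation of the β-keto acid leaves the methyl ketone with no stereocentre.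

Step 2
Reactants: 5 (5E,9E)-6,10,14-trimethylpentadeca-5,9,13-trien-2-one
Product: 6 2-methyl-2-[(3E,7E)-4,8,12-trimethyltrideca-3,7,11-trien-1-yl]-1,3-dioxolane
Conditions: HOCH2CH2OH, PPTS (cat.), benzene, reflux, Dean–Stark
Reagents that add atoms: ethylene glycol, OCCO
Why: Acid-catalysed ketalisation with azeotropic removal of water masks the ketone against the silyl anion of step 5, and PPTS is too weak an acid to protonate the trisubstituted alkenes.

Step 3
Reactants: 6 2-methyl-2-[(3E,7E)-4,8,12-trimethyltrideca-3,7,11-trien-1-yl]-1,3-dioxolane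
Product: 7 (2E,6E,10E)-2,6,10-trimethyl-13-(2-methyl-1,3-dioxolan-2-yl)trideca-2,6,10-trien-1-ol
Conditions: SeO2 (0.3 equiv), t-BuOOH (70% aq.), salicylic acid (cat.), CH2Cl2, 0 °C → rt
Reagents that add atoms: tert-butyl hydroperoxide, CC(C)(C)OO; selenium dioxide (catalytic oxygen relay), O=[Se]=O
Why: Selenium dioxide allylic oxidation (ene reaction, then [2,3]-sigmatropic shift) attacks the (E)-methyl of the terminal, most electron-rich alkene, so the (E)-CH2OH geometry that later defines C4 is fixed here, in an expected yield of about 40–50%.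

Step 4
Reactants: 7 (2E,6E,10E)-2,6,10-trimethyl-13-(2-methyl-1,3-dioxolan-2-yl)trideca-2,6,10-trien-1-ol
Product: 8 2-[(3E,7E,11E)-13-chloro-4,8,12-trimethyltrideca-3,7,11-trien-1-yl]-2-methyl-1,3-dioxolane
Conditions: PPh3, CCl4, 60 °C
Reagents that add atoms: carbon tetrachloride, ClC(Cl)(Cl)Cl
Why: Appel chlorination displaces the alkoxyphosphonium group by SN2 under neutral conditions, so the primary allylic alcohol gives the primary chloride without allylic shift or E/Z erosion and the ketal survives.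

Step 5
Reactants: 8 2-[(3E,7E,11E)-13-chloro-4,8,12-trimethyltrideca-3,7,11-trien-1-yl]-2-methyl-1,3-dioxolane
Product: 9 dimethyl(phenyl)[(2E,6E,10E)-2,6,10-trimethyl-13-(2-methyl-1,3-dioxolan-2-yl)trideca-2,6,10-trien-1-yl]silane
Conditions: PhMe2SiLi (preformed 1 M solution in THF, 1.2 equiv), THF, −78 → −40 °C
Reagents that add atoms: dimethylphenylsilyllithium, [Li][Si](C)(C)c1ccccc1
Why: The silyl anion displaces the primary allylic chloride by SN2 at the unhindered CH2 (attack at the more hindered γ-carbon is disfavoured), giving the (E)-allylsilane with the geometry retained, while the ketal is inert to the silyllithium.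

Step 6
Reactants: 9 dimethyl(phenyl)[(2E,6E,10E)-2,6,10-trimethyl-13-(2-methyl-1,3-dioxolan-2-yl)trideca-2,6,10-trien-1-yl]silane
Product: 10 (5E,9E,13E)-15-[dimethyl(phenyl)silyl]-6,10,14-trimethylpentadeca-5,9,13-trien-2-one
Conditions: PPTS (cat.), acetone–H2O 10:1, 45 °C
Reagents that add atoms: water, O
Why: Mild acid-catalysed ketal hydrolysis frees the ketone that will terminate the cyclisation, and PPTS is far too weak to protodesilylate the allylsilane.

Step 7
Reactants: 10 (5E,9E,13E)-15-[dimethyl(phenyl)silyl]-6,10,14-trimethylpentadeca-5,9,13-trien-2-one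
Product: 11 18-[dimethyl(phenyl)silyl]-8α,13-epoxy-14,15-dinorlabd-12-ene
Conditions: (S,S)-IDPi Brønsted acid HN[P(=NSO2C6F5)(O2C20H10Ar2)]2 from (S)-BINOL with Ar = 1-pyrenyl at the 3,3'-positions (5 mol %), (CF3)3COH–CH2Cl2 1:1, −40 °C, 72 h
Reagents that add atoms: none
Why: Proposed new method: the confined chiral acid protonates C3 of the terminal allylsilane, which is by far the most nucleophilic alkene (an oxygen substituent at C18 would instead shut down initiation at this end), the C18–Si bond stabilises the developing C4 cation by hyperconjugation while the pre-folded chair–chair triene adds in concerted anti fashion faster than silicon is lost (no nucleophilic counter-ion, non-nucleophilic fluorinated solvent), the C8 cation is captured on its α face by the ketone oxygen and the oxocarbenium ion loses H-12 to regenerate the acid; the (E)-CH2Si group ends equatorial (4α, and the bulky group prefers this position even if the cation is discrete), each E-alkene delivers the trans-anti relationships (5α-H, 10β-CH3, 9α-H, 8α-O), and the absolute sense is fixed by the catalyst pocket in the first ring closure; the closest known reaction types are the IDPi-catalysed enantioselective cyclisation of homofarnesol to ambrox in fluorinated alcohol, the acid-mediated cyclisation of farnesylacetone to sclareol oxide, and allylsilane annulations in which a β-silyl cation is intercepted with silicon retained.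

Step 8
Reactants: 11 18-[dimethyl(phenyl)silyl]-8α,13-epoxy-14,15-dinorlabd-12-ene
Product: 12 8α,13-epoxy-14,15-dinorlabd-12-en-18-ol
Conditions: KH, t-BuOOH, TBAF, NMP, 70 °C
Reagents that add atoms: tert-butyl hydroperoxide, CC(C)(C)OO
Why: Tamao–Fleming oxidation under basic conditions (peroxide and fluoride attack at silicon, loss of the phenyl group, 1,2-shift of the neopentyl carbon from silicon to oxygen) turns C18–Si into C18–OH, and the acid-sensitive enol ether, which protects both the C13 ketone and the 8-oxygen, is inert to base.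

Step 9
Reactants: 12 8α,13-epoxy-14,15-dinorlabd-12-en-18-ol
Product: 13 8α,13-epoxy-14,15-dinorlabd-12-en-18-yl acetate
Conditions: Ac2O, pyridine, DMAP (cat.), CH2Cl2, rt
Reagents that add atoms: acetic anhydride, CC(=O)OC(C)=O
Why: DMAP-catalysed acylation of the only hydroxyl group (primary, neopentyl) installs the 18-acetate under basic conditions that do not touch the enol ether.

Step 10
Reactants: 13 8α,13-epoxy-14,15-dinorlabd-12-en-18-yl acetate
Product: 14 8α-hydroxy-13-oxo-14,15-dinorlabdan-18-yl acetate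
Conditions: 0.5 M aq. oxalic acid, THF, rt
Reagents that add atoms: water, O
Why: Acid-catalysed enol ether hydrolysis (protonation at C12, water adds to the oxocarbenium carbon C13) releases the methyl ketone and the tertiary 8α-hydroxyl without breaking the C8–O bond, so C8 keeps its configuration and the acetate survives the mild acid.

Step 11
Reactants: 14 8α-hydroxy-13-oxo-14,15-dinorlabdan-18-yl acetate; 15 prop-2-en-1-yl 2-(diethoxyphosphoryl)acetate
Product: 16 prop-2-en-1-yl (13E)-18-acetoxy-8α-hydroxylabd-13-en-15-oate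
Conditions: 15 (1.6 equiv), NaH (1.5 equiv), THF, 0 °C; then 14, 0 → 45 °C
Reagents that add atoms: none
Why: Horner–Wadsworth–Emmons olefination of the methyl ketone gives mainly the (E)-trisubstituted enoate (about 5:1, the Z isomer removed by chromatography), and keeping NaH below the amount of 15 avoids a C8 alkoxide and with it oxa-Michael closure onto the new enoate.

Step 12
Reactants: 16 prop-2-en-1-yl (13E)-18-acetoxy-8α-hydroxylabd-13-en-15-oate
Product: 17 (13E)-18-acetoxy-8α-hydroxylabd-13-en-15-oic acid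
Conditions: Pd(PPh3)4 (5 mol %), morpholine, THF, rt
Reagents that add atoms: none
Why: Tsuji–Trost deallylation: zerovalent palladium ionises the allyl ester to a π-allyl complex that morpholine captures, freeing the acid under neutral conditions that leave the acetate, the tertiary alcohol and the (E)-enoate untouched.

## Compound list

1 | (2E,6E)-1-bromo-3,7,11-trimethyldodeca-2,6,10-triene ((E,E)-farnesyl bromide) | CC(C)=CCC/C(C)=C/CC/C(C)=C/CBr | starting material
2 | ethyl 3-oxobutanoate (ethyl acetoacetate) | CCOC(=O)CC(C)=O | starting material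
3 | ethyl (4E,8E)-2-acetyl-5,9,13-trimethyltetradeca-4,8,12-trienoate (keto ester, racemic at C2) | CCOC(=O)C(C/C=C(\C)CC/C=C(\C)CCC=C(C)C)C(C)=O | intermediate
4 | (4E,8E)-2-acetyl-5,9,13-trimethyltetradeca-4,8,12-trienoic acid (keto acid, racemic at C2) | OC(=O)C(C/C=C(\C)CC/C=C(\C)CCC=C(C)C)C(C)=O | intermediate
5 | (5E,9E)-6,10,14-trimethylpentadeca-5,9,13-trien-2-one ((E,E)-farnesylacetone) | CC(C)=CCC/C(C)=C/CC/C(C)=C/CCC(C)=O | intermediate
6 | 2-methyl-2-[(3E,7E)-4,8,12-trimethyltrideca-3,7,11-trien-1-yl]-1,3-dioxolane | CC(C)=CCC/C(C)=C/CC/C(C)=C/CCC1(C)OCCO1 | intermediate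
7 | (2E,6E,10E)-2,6,10-trimethyl-13-(2-methyl-1,3-dioxolan-2-yl)trideca-2,6,10-trien-1-ol | OC/C(C)=C/CC/C(C)=C/CC/C(C)=C/CCC1(C)OCCO1 | intermediate
8 | 2-[(3E,7E,11E)-13-chloro-4,8,12-trimethyltrideca-3,7,11-trien-1-yl]-2-methyl-1,3-dioxolane | ClC/C(C)=C/CC/C(C)=C/CC/C(C)=C/CCC1(C)OCCO1 | intermediate
9 | dimethyl(phenyl)[(2E,6E,10E)-2,6,10-trimethyl-13-(2-methyl-1,3-dioxolan-2-yl)trideca-2,6,10-trien-1-yl]silane | C[Si](C)(c1ccccc1)C/C(C)=C/CC/C(C)=C/CC/C(C)=C/CCC1(C)OCCO1 | intermediate
10 | (5E,9E,13E)-15-[dimethyl(phenyl)silyl]-6,10,14-trimethylpentadeca-5,9,13-trien-2-one | C[Si](C)(c1ccccc1)C/C(C)=C/CC/C(C)=C/CC/C(C)=C/CCC(C)=O | intermediate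
11 | 18-[dimethyl(phenyl)silyl]-8α,13-epoxy-14,15-dinorlabd-12-ene (4α-CH2Si, 4β-CH3, 5α-H, 9α-H, 10β-CH3) | C[Si](C)(c1ccccc1)C[C@]1(C)CCC[C@]2(C)[C@H]3CC=C(C)O[C@]3(C)CC[C@@H]12 | intermediate
12 | 8α,13-epoxy-14,15-dinorlabd-12-en-18-ol | OC[C@]1(C)CCC[C@]2(C)[C@H]3CC=C(C)O[C@]3(C)CC[C@@H]12 | intermediate
13 | 8α,13-epoxy-14,15-dinorlabd-12-en-18-yl acetate | CC(=O)OC[C@]1(C)CCC[C@]2(C)[C@H]3CC=C(C)O[C@]3(C)CC[C@@H]12 | intermediate
14 | 8α-hydroxy-13-oxo-14,15-dinorlabdan-18-yl acetate | CC(=O)OC[C@]1(C)CCC[C@]2(C)[C@@H](CCC(C)=O)[C@](C)(O)CC[C@@H]12 | intermediate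
15 | prop-2-en-1-yl 2-(diethoxyphosphoryl)acetate (allyl diethylphosphonoacetate) | C=CCOC(=O)CP(=O)(OCC)OCC | starting material
16 | prop-2-en-1-yl (13E)-18-acetoxy-8α-hydroxylabd-13-en-15-oate | CC(=O)OC[C@]1(C)CCC[C@]2(C)[C@@H](CC/C(C)=C/C(=O)OCC=C)[C@](C)(O)CC[C@@H]12 | intermediate
17 | (4R,5R,8R,9R,10S,13E)-18-acetoxy-8α-hydroxylabd-13-en-15-oic acid | CC(=O)OC[C@]1(C)CCC[C@]2(C)[C@@H](CC/C(C)=C/C(=O)O)[C@](C)(O)CC[C@@H]12 | target

## Step count and risks

Total step count: 12. Longest linear sequence: 12 steps (1 to 17).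

Steps most likely to fail:

Step 7, the proposed new bicyclisation. The allylsilane may simply be protodesilylated, or the enantioselectivity may be low. The fallback uses known chemistry, sets out from 7 and comes back at 12, and needs no silicon at C18. PPTS in wet acetone gives (5E,9E,13E)-15-hydroxy-6,10,14-trimethylpentadeca-5,9,13-trien-2-one F1. Sharpless asymmetric epoxidation (Ti(OiPr)4, L-(+)-diethyl tartrate, t-BuOOH, 4 Å sieves, CH2Cl2, −20 °C) gives (5E,9E)-12-[(2S,3S)-3-(hydroxymethyl)-3-methyloxiran-2-yl]-6,10-dimethyldodeca-5,9-dien-2-one F2. TBDPSCl and imidazole give the non-participating silyl ether (5E,9E)-12-[(2S,3S)-3-{[(tert-butyldiphenylsilyl)oxy]methyl}-3-methyloxiran-2-yl]-6,10-dimethyldodeca-5,9-dien-2-one F3. SnCl4 in CH2Cl2 at −78 °C then effects the classical epoxide-initiated cationic bicyclisation, terminated by the ketone, to 18-[(tert-butyldiphenylsilyl)oxy]-8α,13-epoxy-14,15-dinorlabd-12-en-3β-ol F4; the epoxide configuration fixes the absolute sense and the (E)-CH2OSi group again ends 4α. Barton–McCombie deoxygenation follows: NaH, CS2 and MeI give O-{18-[(tert-butyldiphenylsilyl)oxy]-8α,13-epoxy-14,15-dinorlabd-12-en-3β-yl} S-methyl carbonodithioate F5, and Bu3SnH with AIBN in toluene at 110 °C gives tert-butyl[(8α,13-epoxy-14,15-dinorlabd-12-en-18-yl)oxy]diphenylsilane F6. TBAF in THF then gives 12.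

Step 5, the silyl anion substitution. Attack at the γ-carbon or Wurtz-type coupling could erode the yield. The fallback sets out from 7 and comes back at 9. Ac2O and pyridine give (2E,6E,10E)-2,6,10-trimethyl-13-(2-methyl-1,3-dioxolan-2-yl)trideca-2,6,10-trien-1-yl acetate F7. With PhMe2Si–SiMe2Ph, the zerovalent palladium complex Pd(dba)2 (5 mol %) and LiCl in DMF at 100 °C, F7 undergoes the known palladium-catalysed allylic silylation through a π-allyl intermediate; silicon goes to the unsubstituted terminus and gives 9, whose E/Z ratio must be checked.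

Step 8, the basic Tamao–Fleming oxidation of a neopentyl CH2–Si next to a quaternary carbon. It may stall or give partial desilylation. The fallback sets out from 11 and comes back at 14. Aqueous oxalic acid in THF opens the enol ether to 18-[dimethyl(phenyl)silyl]-8α-hydroxy-14,15-dinorlabdan-13-one F8. The classical electrophilic Fleming oxidation (KBr, AcOOH, NaOAc, AcOH, rt; ipso-bromodesilylation of the phenyl group, then peracid-induced carbon migration) gives 8α,18-dihydroxy-14,15-dinorlabdan-13-one F9. Ac2O and pyridine at 0 °C without DMAP acetylate only the primary hydroxyl and give 14.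

Further compounds
F1 | step 7 | (5E,9E,13E)-15-hydroxy-6,10,14-trimethylpentadeca-5,9,13-trien-2-one | OC/C(C)=C/CC/C(C)=C/CC/C(C)=C/CCC(C)=O
F2 | step 7 | (5E,9E)-12-[(2S,3S)-3-(hydroxymethyl)-3-methyloxiran-2-yl]-6,10-dimethyldodeca-5,9-dien-2-one | OC[C@]1(C)O[C@H]1CC/C(C)=C/CC/C(C)=C/CCC(C)=O
F3 | step 7 | (5E,9E)-12-[(2S,3S)-3-{[(tert-butyldiphenylsilyl)oxy]methyl}-3-methyloxiran-2-yl]-6,10-dimethyldodeca-5,9-dien-2-one | CC(C)(C)[Si](c1ccccc1)(c1ccccc1)OC[C@]1(C)O[C@H]1CC/C(C)=C/CC/C(C)=C/CCC(C)=O
F4 | step 7 | 18-[(tert-butyldiphenylsilyl)oxy]-8α,13-epoxy-14,15-dinorlabd-12-en-3β-ol | CC(C)(C)[Si](c1ccccc1)(c1ccccc1)OC[C@]1(C)[C@@H](O)CC[C@]2(C)[C@H]3CC=C(C)O[C@]3(C)CC[C@@H]12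
F5 | step 7 | O-{18-[(tert-butyldiphenylsilyl)oxy]-8α,13-epoxy-14,15-dinorlabd-12-en-3β-yl} S-methyl carbonodithioate | CC(C)(C)[Si](c1ccccc1)(c1ccccc1)OC[C@]1(C)[C@@H](OC(=S)SC)CC[C@]2(C)[C@H]3CC=C(C)O[C@]3(C)CC[C@@H]12
F6 | step 7 | tert-butyl[(8α,13-epoxy-14,15-dinorlabd-12-en-18-yl)oxy]diphenylsilane | CC(C)(C)[Si](c1ccccc1)(c1ccccc1)OC[C@]1(C)CCC[C@]2(C)[C@H]3CC=C(C)O[C@]3(C)CC[C@@H]12
F7 | step 5 | (2E,6E,10E)-2,6,10-trimethyl-13-(2-methyl-1,3-dioxolan-2-yl)trideca-2,6,10-trien-1-yl acetate | CC(=O)OC/C(C)=C/CC/C(C)=C/CC/C(C)=C/CCC1(C)OCCO1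
F8 | step 8 | 18-[dimethyl(phenyl)silyl]-8α-hydroxy-14,15-dinorlabdan-13-one | C[Si](C)(c1ccccc1)C[C@]1(C)CCC[C@]2(C)[C@@H](CCC(C)=O)[C@](C)(O)CC[C@@H]12
F9 | step 8 | 8α,18-dihydroxy-14,15-dinorlabdan-13-one | OC[C@]1(C)CCC[C@]2(C)[C@@H](CCC(C)=O)[C@](C)(O)CC[C@@H]12
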